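The target is methyl shikimate carrying three different acyl groups. The plan cuts its cyclohexene ring (C1 to C6, shikimate numbering) into three two-carbon pieces. C1/C2 come from methyl propiolate and C3/C4 from acetylene. C5/C6 come from the vinyl ester of (S)-3-methylpentanoic acid, the acid that O5 bears in the target. One rhodium-catalysed [2+2+2] cycloaddition forms C2–C3, C4–C5 and C6–C1. It closes the ring as a 1,3-dienoate, delivers O5 already acylated and sets C5. The precursors are three simple π components, and only one has to be made. C5 then steers a cis-dihydroxylation of C3=C4, and the diol is differentiated through a cyclic orthoacetate.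

Key step: step 2

Numbering and abbreviations: C1 bears CO2Me, C2 is the alkene CH, C3/C4/C5 bear oxygen, C6 is CH2; cod = 1,5-cyclooctadiene, BINAP = 2,2'-bis(diphenylphosphino)-1,1'-binaphthyl, NMO = N-methylmorpholine N-oxide.

Assumption: one enantiomer of BINAP, to be assigned by a test reaction, leads to 5R; the sense of induction cannot be derived for this new combination of partners, so it would be checked by correlating 7 with natural (−)-shikimic acid.

Step 1
Reactants: 1 (S)-3-methylpentanoic acid; 2 vinyl acetate
Product: 3 vinyl (S)-3-methylpentanoate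
Conditions: Pd(OAc)2 (5 mol %), KOH (10 mol %), 2 as solvent (large excess), rt; distillation
Reagents that add atoms: none
Why: Transvinylation catalysed by divalent palladium (oxypalladation of 2 by the carboxylate, then β-acetoxy elimination) is an equilibrium pulled forward by the excess of 2 and does not touch the β-stereocentre of 1.

Step 2
Reactants: 3 vinyl (S)-3-methylpentanoate; 4 methyl propiolate; 5 acetylene
Product: 6 methyl (5R)-5-[(3S)-3-methylpentanoyloxy]cyclohexa-1,3-diene-1-carboxylate
Conditions: [Rh(cod)2]BF4 (10 mol %), BINAP (10 mol %, the enantiomer that furnishes the 5R diene), CH2Cl2, H2 (1 atm, 30 min) then Ar purge; 2,6-di-tert-butylpyridine (20 mol %), 3 (3 equiv, excess recovered by distillation), 5 (1 atm), 4 added by syringe pump over 12 h, 0 °C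
Reagents that add atoms: none
Why: Proposed new method: after hydrogenative removal of cod, the cationic monovalent rhodium diphosphine fragment should couple electron-poor 4 and 5 oxidatively, forming C2–C3 at the propiolate carbon with the larger LUMO coefficient, so that a trivalent rhodacyclopentadiene results with ester-bearing C1 and unsubstituted C4 on the metal. Vinyl ester 3, bound through its alkene and its acyl oxygen, should insert into the less hindered and more nucleophilic Rh–C4 bond in the charge-controlled sense that enol esters show in Heck-type insertions at cationic diphosphine metal centres (carbon to the oxygen-bearing C5, metal to the terminal C6), and the cyclohexadiene ring is closed by C6–C1 reductive elimination from the seven-membered rhodacycle, a formal [2+2+2] cycloaddition overall. The closest known reaction types are the enantioselective cationic rhodium [2+2+2] cycloadditions of diynes with alkenes, the cross-trimerisation of two unlike alkynes with a chelating acrylamide, and the use of enol acetates as alkyne surrogates in which the carboxylic acid is lost; a fully intermolecular trio that keeps the enol ester oxygen has not been shown. C5 is the only new stereocentre and is fixed in the insertion by the twofold-symmetric binaphthyl diphosphine, whose phenyl quadrants leave one face of the chelated alkene open, while the remote centre of the acyl chain should have no say. Three selectivities are needed: cross-selection of the three partners, which rests on the electronic mismatch of 4 and 5, on the low stationary concentration of 4 and on the excess of chelating 3; head-to-tail orientation, which rests on the polarisation of 4 and of 3; and survival of the C5–O bond against β-acyloxy elimination and aromatisation, which rests on the rigid metallacycle, the low temperature and the hindered base that traps adventitious acid. Diene 6 should be filtered through neutral Al2O3 and carried straight into step 3.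

Step 3
Reactants: 6 methyl (5R)-5-[(3S)-3-methylpentanoyloxy]cyclohexa-1,3-diene-1-carboxylate
Product: 7 methyl (3R,4R,5R)-3,4-dihydroxy-5-[(3S)-3-methylpentanoyloxy]cyclohex-1-ene-1-carboxylate (methyl 5-O-acylshikimate; O3 and O4 cis and both trans to O5; C4 reads R here only through CIP ranking and has the geometry of the target)
Conditions: OsO4 (3 mol %), NMO (1.1 equiv), acetone/H2O, 0 °C
Reagents that add atoms: osmium tetroxide, O=[Os](=O)(=O)=O; N-methylmorpholine N-oxide, C[N+]1([O-])CCOCC1; water, O
Why: In this Upjohn dihydroxylation OsO4 should choose the electron-richer disubstituted C3=C4 bond over the ester-conjugated trisubstituted C1=C2 bond and add suprafacially from the ring face opposite the allylic C5 acyloxy group, which sets C3 and C4 cis to each other and trans to O5, as is established for 5-oxygenated cyclohexa-1,3-diene-1-carboxylates.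

Step 4
Reactants: 7 methyl (3R,4R,5R)-3,4-dihydroxy-5-[(3S)-3-methylpentanoyloxy]cyclohex-1-ene-1-carboxylate
Product: 9 methyl (3R,4S,5R)-3-acetoxy-4-hydroxy-5-[(3S)-3-methylpentanoyloxy]cyclohex-1-ene-1-carboxylate, via cyclic orthoacetate 8 (not isolated)
Conditions: MeC(OMe)3 (3 equiv), PPTS (5 mol %), CH2Cl2, rt; then AcOH/H2O 4:1, 0 °C
Reagents that add atoms: trimethyl orthoacetate, CC(OC)(OC)OC; water, O
Why: Acid-catalysed orthoester exchange ties the cis-3,4-diol into the 2-methoxy-2-methyl-1,3-dioxolane 8, and its kinetic hydrolysis through the hemi-orthoester should follow the well-documented stereoelectronic preference for axial ester and equatorial alcohol, which in the shikimate half-chair (O3 pseudoaxial, O4 and O5 equatorial) puts the acetate on O3 without touching any stereocentre.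

Step 5
Reactants: 9 methyl (3R,4S,5R)-3-acetoxy-4-hydroxy-5-[(3S)-3-methylpentanoyloxy]cyclohex-1-ene-1-carboxylate; 10 (R)-2-methylbutanoic acid
Product: 11 methyl (3R,4S,5R)-3-acetoxy-4-[(2R)-2-methylbutanoyloxy]-5-[(3S)-3-methylpentanoyloxy]cyclohex-1-ene-1-carboxylate (CNP0188172.1)
Conditions: DCC (1.5 equiv), DMAP (0.2 equiv), 10 (1.5 equiv), CH2Cl2, 0 °C to rt
Reagents that add atoms: none
Why: Steglich esterification acylates the only free hydroxyl with retention at C4 because the C4–O bond is never broken, and catalytic DMAP at low temperature should suppress both epimerisation of the α-stereocentre of 10 and acetate migration from O3 to O4.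

Compound list
1 | (S)-3-methylpentanoic acid | CC[C@H](C)CC(=O)O | starting material
2 | vinyl acetate | C=COC(C)=O | starting material
3 | vinyl (S)-3-methylpentanoate | C=COC(=O)C[C@@H](C)CC | intermediate
4 | methyl propiolate | C#CC(=O)OC | starting material
5 | acetylene | C#C | starting material
6 | methyl (5R)-5-[(3S)-3-methylpentanoyloxy]cyclohexa-1,3-diene-1-carboxylate | CC[C@H](C)CC(=O)O[C@@H]1CC(C(=O)OC)=CC=C1 | intermediate
7 | methyl (3R,4R,5R)-3,4-dihydroxy-5-[(3S)-3-methylpentanoyloxy]cyclohex-1-ene-1-carboxylate | CC[C@H](C)CC(=O)O[C@@H]1CC(C(=O)OC)=C[C@@H](O)[C@H]1O | intermediate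
8 | 3,4-O-(1-methoxyethylidene) derivative of 7 (cis-fused cyclic orthoacetate, both epimers at the orthoester carbon) | CC[C@H](C)CC(=O)O[C@@H]1CC(C(=O)OC)=C[C@H]2OC(C)(OC)O[C@@H]12 | intermediate
9 | methyl (3R,4S,5R)-3-acetoxy-4-hydroxy-5-[(3S)-3-methylpentanoyloxy]cyclohex-1-ene-1-carboxylate | CC[C@H](C)CC(=O)O[C@@H]1CC(C(=O)OC)=C[C@@H](OC(C)=O)[C@H]1O | intermediate
10 | (R)-2-methylbutanoic acid | CC[C@@H](C)C(=O)O | starting material
11 | methyl (3R,4S,5R)-3-acetoxy-4-[(2R)-2-methylbutanoyloxy]-5-[(3S)-3-methylpentanoyloxy]cyclohex-1-ene-1-carboxylate | CC[C@H](C)CC(=O)O[C@@H]1CC(C(=O)OC)=C[C@@H](OC(C)=O)[C@H]1OC(=O)[C@H](C)CC | target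

Total step count: 5
Longest linear sequence: 5 steps (1 → 3 → 6 → 7 → 9 → 11)

Steps most likely to fail

1. Step 2.
- **What may go wrong:** Homotrimerisation or polymerisation of the alkynes may outrun the cross-coupling. The vinyl ester may insert with the opposite orientation, or the metal alkyl may undergo β-acyloxy elimination. The diene may aromatise by loss of the acid, or facial discrimination may be poor.
- **Fallback:** It uses known chemistry only, sets out from acid 1 and comes back at 6. Furan and 3-acryloyl-1,3-oxazolidin-2-one undergo the enantioselective Diels–Alder reaction under the divalent copper catalyst [Cu((R,R)-t-Bu-box)](SbF6)2 (t-Bu-box = 2,2'-isopropylidenebis(4-tert-butyl-2-oxazoline)) in CH2Cl2 at −78 °C. This should give the endo imide 3-[(1R,2R,4R)-7-oxabicyclo[2.2.1]hept-5-ene-2-carbonyl]-1,3-oxazolidin-2-one F1. Methanolysis with MeOMgBr in MeOH/CH2Cl2 at −20 °C should give methyl (1R,2R,4R)-7-oxabicyclo[2.2.1]hept-5-ene-2-carboxylate F2. LiN(SiMe3)2 in THF at −78 °C then opens the oxygen bridge by E1cB elimination. The bridgehead C4 is kept as the carbinol centre of methyl (5R)-5-hydroxycyclohexa-1,3-diene-1-carboxylate F3. Steglich esterification of this alcohol with 1 (DCC, catalytic DMAP, CH2Cl2, 0 °C) delivers 6.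

2. Step 4.
- **What may go wrong:** The hemi-orthoester may collapse toward the wrong oxygen. Acyl groups may also migrate among O3, O4 and O5 during hydrolysis and chromatography.
- **Fallback:** It sets out from 7 and comes back at 11, replacing stereoelectronic control by steric differentiation with a temporary silyl group. TBSCl and imidazole in DMF at 0 °C should silylate the allylic O3, since O4 is flanked by oxygenated carbons on both sides. The product is methyl 3-O-(tert-butyldimethylsilyl)-5-O-[(S)-3-methylpentanoyl]shikimate F6. Steglich esterification with 10 should give methyl 3-O-(tert-butyldimethylsilyl)-4-O-[(R)-2-methylbutanoyl]-5-O-[(S)-3-methylpentanoyl]shikimate F7. HF·pyridine in THF at 0 °C should free O3 under non-basic conditions to give methyl 4-O-[(R)-2-methylbutanoyl]-5-O-[(S)-3-methylpentanoyl]shikimate F8. Immediate acetylation (Ac2O, pyridine, catalytic DMAP, 0 °C) gives 11.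

3. Step 3.
- **What may go wrong:** Facial selectivity may be insufficient, or the C1=C2 bond may be oxidised further. Aromatisation and acyl migration may occur in the aqueous amine medium.
- **Fallback:** It sets out from 6 and comes back at 7, running under anhydrous conditions through an epoxide that is opened with net retention. Buffered mCPBA (Na2HPO4, CH2Cl2, 0 °C) should epoxidise the electron-richer C3=C4 bond from the face opposite O5. This gives methyl (1R,5R,6S)-5-[(3S)-3-methylpentanoyloxy]-7-oxabicyclo[4.1.0]hept-2-ene-3-carboxylate F4, which can be freed of any facial isomer by chromatography. Zerovalent palladium (Pd(PPh3)4, 5 mol %) with PhB(OH)2 in THF ionises the allylic C3–O bond with inversion. The boron-tethered oxygen is then delivered to C3 anti to the metal. This double inversion is known for γ,δ-epoxy-α,β-unsaturated esters and should give the cis-fused 3,4-O-phenylboranediyl derivative of 7 F5. Exchange with pinacol releases 7.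

Further compounds
F1 | step 2 | 3-[(1R,2R,4R)-7-oxabicyclo[2.2.1]hept-5-ene-2-carbonyl]-1,3-oxazolidin-2-one (endo) | O=C1OCCN1C(=O)[C@@H]1C[C@@H]2C=C[C@H]1O2
F2 | step 2 | methyl (1R,2R,4R)-7-oxabicyclo[2.2.1]hept-5-ene-2-carboxylate (endo) | COC(=O)[C@@H]1C[C@@H]2C=C[C@H]1O2
F3 | step 2 | methyl (5R)-5-hydroxycyclohexa-1,3-diene-1-carboxylate | O[C@@H]1CC(C(=O)OC)=CC=C1
F4 | step 3 | methyl (1R,5R,6S)-5-[(3S)-3-methylpentanoyloxy]-7-oxabicyclo[4.1.0]hept-2-ene-3-carboxylate (oxirane anti to O5) | CC[C@H](C)CC(=O)O[C@@H]1CC(C(=O)OC)=C[C@H]2O[C@@H]12
F5 | step 3 | 3,4-O-phenylboranediyl derivative of 7 (cis-fused cyclic phenylboronate) | CC[C@H](C)CC(=O)O[C@@H]1CC(C(=O)OC)=C[C@H]2OB(c3ccccc3)O[C@@H]12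
F6 | step 4 | methyl 3-O-(tert-butyldimethylsilyl)-5-O-[(S)-3-methylpentanoyl]shikimate | CC[C@H](C)CC(=O)O[C@@H]1CC(C(=O)OC)=C[C@@H](O[Si](C)(C)C(C)(C)C)[C@H]1O
F7 | step 4 | methyl 3-O-(tert-butyldimethylsilyl)-4-O-[(R)-2-methylbutanoyl]-5-O-[(S)-3-methylpentanoyl]shikimate | CC[C@H](C)CC(=O)O[C@@H]1CC(C(=O)OC)=C[C@@H](O[Si](C)(C)C(C)(C)C)[C@H]1OC(=O)[C@H](C)CC
F8 | step 4 | methyl 4-O-[(R)-2-methylbutanoyl]-5-O-[(S)-3-methylpentanoyl]shikimate | CC[C@H](C)CC(=O)O[C@@H]1CC(C(=O)OC)=C[C@@H](O)[C@H]1OC(=O)[C@H](C)CC
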